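1. The saturation level of dissolved gas is 0.023 mM in every flask, and that level is smaller than the smallest charge, 0.13 mM. Dissolved gas must therefore be refilled as target forms, counted here as one gas per target.

| flask | starting material | gas phase | remark | time |
|---|---|---|---|---|
| west | 0.13 mM | 0.023 mM (held) | run made earlier |  |
| south | 0.36 mM | 0.023 mM (held) | run made earlier |  |
| north-east | 1.2 mM | 0.023 mM (held) | run made earlier |  |
| eta | 0.15 mM | 0.023 mM (held) |  | 2.0 min |
| zeta | 0.80 mM | 0.023 mM (held) |  | 2.0 min |
| theta | 1.0 mM | 0.023 mM (held) |  | 2.0 min |
| epsilon | 0.30 mM | 0.023 mM (held) |  | 2.0 min |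
| alpha | 0.50 mM | 0.023 mM (held) |  | 2.0 min |

| run | time / s | target / % |
|---|---|---|
| west | 10.0 | 4.7 |
| west | 15.0 | 9.3 |
| west | 30.0 | 20.1 |
| west | 40.0 | 25.8 |
| west | 60.0 | 36.7 |
| south | 12.0 | 4.8 |
| south | 25.0 | 10.3 |
| south | 40.0 | 17.9 |
| south | 50.0 | 21.5 |
| south | 60.0 | 26.4 |
| north-east | 12.0 | 1.4 |
| north-east | 25.0 | 4.8 |
| north-east | 40.0 | 7.8 |
| north-east | 50.0 | 9.2 |
| north-east | 60.0 | 11.1 |

(standard deviation of a reading: 0.5 percentage points)

- all flasks from highest to lowest amount of target, in percent of the starting material charged, at 2.0 min (eta / zeta / theta / epsilon / alpha)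
- the amount of target, in percent of the starting material charged of the flask you put first, at 2.0 min
- the amount of target, in percent of the starting material charged of the flask you put last, at 2.0 min

- the earlier runs were read with a standard deviation of 0.5 percentage points
- at the start none of the gas phase is in solution

2. The first time is the reaction time. The west run, with the smallest charge of the earlier runs, reached a fraction 36.7 % at 60.0 s, which reads as a first-order time of 131 s.

3. The second time comes from the supply. Over the same 60.0 s, target formed at 7.95 × 10⁻⁴ mM s⁻¹ in the west run and 0.00222 mM s⁻¹ in the north-east run. The charge rose 9.23-fold but the rate only 2.79-fold, so gas transfer reads as the rate-limiting step at high charge.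

4. The supply time is the charge divided by the north-east rate, taken as an estimate of the ceiling: 450 s for theta and 67.6 s for eta. Against the reaction time, the ratio is 3.44 for theta and 0.516 for eta. The fraction should therefore fall as the charge rises. The supply time of theta is longer than the reaction time, so the fraction of theta is reckoned as time over supply time, 26.6 %.

5. The forecast gives eta > epsilon > alpha > zeta > theta, with top 62 % (58 % to 66 %) and low 24.5 % (22 % to 27 %). Its ground is that “The dissolved gas is being consumed faster than it is supplied”. Its low lies below the reckoning of step 4.

6. The simulation gives this: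

    gas phase ⇌ dissolved gas, rate k1*(csat - [dissolved gas]) (kL = 0.120 s⁻¹)
    starting material → side product (k = 0.00770 s⁻¹)
    starting material + dissolved gas → target (k = 780 M⁻¹ s⁻¹)
    dissolved gas → decomposed reagent (k = 0.00820 s⁻¹)

The order is eta > epsilon > alpha > zeta > theta, with eta at 51.6 % and theta at 24.2 %. The forecast's order and low hold, but its top stands 10 percentage points high, at what first order to completion through the last west reading gives. Theta read earlier, at 80 s, keeps its supply time of 450 s, so the reckoning gives 17.8 %. That flask holds 17.1 % target, with 41 % of the charge left as starting material.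

The readings were generated by integration for an exercise; the scatter is artificial.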